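## Retrosynthetic overview

1. The C4 methylidene comes from a C4 ketone by a final Wittig reaction; the free phenol comes from an aryl methyl ether; the C4 ketone is masked as a dioxolane through the middle of the route.
2. The C8 methyl comes from a C8 ketone by methylenation and hydrogenation.
3. The C9 quaternary centre comes from two α′-alkylations of a ring B enone, benzyl bromide first and methyl iodide last.
4. The ring B enone comes from a [4+2] cycloaddition of (S)-carvone (ring A, bought) with a 2-silyloxybuta-1,3-diene, then Saegusa–Ito oxidation. The carvone stereocentre fixes C5 and C10 (cis fusion) and its isopropenyl group is then excised.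
5. Ring order: ring A is bought, ring B is formed by the Diels–Alder reaction, the arene is bought as the benzyl bromide.

Assumption: the SMILES is taken literally (cis-fused decalin with C5–CH3, H-10, C9–CH3 and C8–CH3 on one face and the benzyl group on the other), and (S)-(+)-carvone, but-3-en-2-one and methyl 3-(bromomethyl)-4-methoxybenzoate are bought.

Locants in the names: C1–C4 are ring A (C4 carries the oxygen or the methylidene), C5 is the angular-methyl carbon, C6–C9 are ring B, C10 is the ring-fusion CH. β is the face of the C5 methyl; H-10 is β in every bicyclic compound (cis fusion).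

## Route

Step 1
Reactants: 1 but-3-en-2-one
Product: 2 2-(tert-butyldimethylsilyloxy)buta-1,3-diene
Conditions: TBSOTf, Et3N, Et2O, 0 °C → rt
Reagents that add atoms: tert-butyldimethylsilyl trifluoromethanesulfonate, CC(C)(C)[Si](C)(C)OS(=O)(=O)C(F)(F)F
Why: Soft enolisation and O-silylation of the methyl ketone give the cross-conjugated 2-silyloxydiene; no stereocentre is formed.

Step 2
Reactants: 3 (S)-(+)-carvone; 2 2-(tert-butyldimethylsilyloxy)buta-1,3-diene
Product: 4 8-(tert-butyldimethylsilyloxy)-2β-isopropenyl-5β-methyl-10β-H-decal-7-en-4-one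
Conditions: EtAlCl2 (30 mol %), toluene, −20 °C → rt
Reagents that add atoms: none
Why: Lewis-acid-catalysed Diels–Alder cycloaddition in which the diene CH2 next to the silyloxy carbon bonds to the enone β-carbon ("para" regiochemistry) and the diene adds to the enone face opposite the isopropenyl group of carvone, so the ring fusion is cis and C5 and C10 are set by the bought stereocentre.

Step 3
Reactants: 4 8-(tert-butyldimethylsilyloxy)-2β-isopropenyl-5β-methyl-10β-H-decal-7-en-4-one
Product: 5 2β-isopropenyl-5β-methyl-10β-H-decal-6-ene-4,8-dione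
Conditions: Pd(OAc)2 (1.1 equiv), MeCN, 40 °C
Reagents that add atoms: none
Why: Saegusa–Ito oxidation: the regiodefined silyl enol ether gives the C7 palladium enolate and β-hydride elimination of H-6 gives only the C6=C7 enone, with no stereocentre touched.

Step 4
Reactants: 5 2β-isopropenyl-5β-methyl-10β-H-decal-6-ene-4,8-dione
Product: 7 5β-methyl-10β-H-decal-6-ene-4,8-dione, via methoxy hydroperoxide 6 (not isolated)
Conditions: O3, MeOH, −78 °C; then FeSO4·7H2O, PhSH, −78 °C → rt
Reagents that add atoms: none
Why: Hydrodealkenylation: the electron-rich isopropenyl group is ozonised much faster than the enone C=C, methanol traps the carbonyl oxide, divalent iron cleaves the O–O bond, the alkoxy radical loses methyl acetate by β-scission and the C2 radical takes hydrogen from PhSH; C2 becomes CH2 and C5 and C10 are untouched.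

Step 5
Reactants: 7 5β-methyl-10β-H-decal-6-ene-4,8-dione
Product: 8 4,4-ethylenedioxy-5β-methyl-10β-H-decal-6-en-8-one
Conditions: HOCH2CH2OH, TsOH·H2O (cat.), benzene, reflux, Dean–Stark
Reagents that add atoms: ethane-1,2-diol, OCCO
Why: Selective ketalisation: the saturated C4 ketone forms the dioxolane while the conjugated C8 ketone is much less electrophilic and stays free; no stereocentre is affected.

Step 6
Reactants: 8 4,4-ethylenedioxy-5β-methyl-10β-H-decal-6-en-8-one; 9 methyl 3-(bromomethyl)-4-methoxybenzoate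
Product: 11 9α-[2-methoxy-5-(methoxycarbonyl)benzyl]-4,4-ethylenedioxy-5β,9β-dimethyl-10β-H-decal-6-en-8-one, via monobenzyl enone 10 (not isolated)
Conditions: LiN(iPr)2 (1.05 equiv), THF, −78 °C; 9, −78 → −20 °C; then LiN(iPr)2 (1.3 equiv), −78 °C; MeI, DMPU, −78 → 0 °C
Reagents that add atoms: iodomethane, CI
Why: Two successive kinetic α′-enolate alkylations (SN2) at C9, the only enolisable carbon (C7 is vinylic, C5 quaternary, C4 masked); the last electrophile, MeI, should enter on the convex β face of the cis-fused dienolate, away from ring A whose C1 sits next to C9 on the α face, so the C9 methyl is β and the benzyl group α.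

Step 7
Reactants: 11 9α-[2-methoxy-5-(methoxycarbonyl)benzyl]-4,4-ethylenedioxy-5β,9β-dimethyl-10β-H-decal-6-en-8-one
Product: 12 9α-[2-methoxy-5-(methoxycarbonyl)benzyl]-4,4-ethylenedioxy-5β,9β-dimethyl-8-methylidene-10β-H-decal-6-ene
Conditions: Ph3PCH3Br, KOtBu, toluene, 90 °C
Reagents that add atoms: methyltriphenylphosphonium bromide, C[P+](c1ccccc1)(c1ccccc1)c1ccccc1.[Br-]
Why: Wittig methylenation of the non-enolisable C8 ketone, which reacts far faster than the methyl ester; no stereocentre changes.

Step 8
Reactants: 12 9α-[2-methoxy-5-(methoxycarbonyl)benzyl]-4,4-ethylenedioxy-5β,9β-dimethyl-8-methylidene-10β-H-decal-6-ene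
Product: 13 9α-[2-methoxy-5-(methoxycarbonyl)benzyl]-4,4-ethylenedioxy-5β,8β,9β-trimethyl-10β-H-decalin
Conditions: H2 (1 atm), 10% Pd/C, EtOAc, rt
Reagents that add atoms: none
Why: Heterogeneous hydrogenation of the diene: with the α-benzyl group equatorial, ring B of the ketal should adopt the chair that holds the C5 and C9 methyls 1,3-diaxial on the β face, so hydrogen is delivered to C8 from the α face and the new methyl ends β, cis to the C9 methyl.

Step 9
Reactants: 13 9α-[2-methoxy-5-(methoxycarbonyl)benzyl]-4,4-ethylenedioxy-5β,8β,9β-trimethyl-10β-H-decalin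
Product: 14 9α-[2-hydroxy-5-(methoxycarbonyl)benzyl]-5β,8β,9β-trimethyl-10β-H-decalin-4-one
Conditions: BBr3, CH2Cl2, −78 → 0 °C; H2O
Reagents that add atoms: none
Why: Lewis-acid O-demethylation of the aryl methyl ether and cleavage of the dioxolane in one operation, done before any alkene is present and cold enough that the methyl benzoate should survive; no stereocentre is epimerisable.

Step 10
Reactants: 14 9α-[2-hydroxy-5-(methoxycarbonyl)benzyl]-5β,8β,9β-trimethyl-10β-H-decalin-4-one
Product: 15 methyl 4-hydroxy-3-{[(1R,2S,4aS,8aR)-1,2,4a-trimethyl-5-methylidenedecahydronaphthalen-1-yl]methyl}benzoate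
Conditions: Ph3PCH3Br, KOtBu (4 equiv of ylide), THF, 65 °C; aq. NH4Cl
Reagents that add atoms: methyltriphenylphosphonium bromide, C[P+](c1ccccc1)(c1ccccc1)c1ccccc1.[Br-]
Why: Wittig methylenation of the hindered C4 ketone with excess ylide; the first equivalent forms the phenoxide, which also deactivates the para ester, and the quaternary C5 next to the ketone cannot epimerise.

## Compound list

1 | but-3-en-2-one (methyl vinyl ketone) | CC(=O)C=C | starting material
2 | 2-(tert-butyldimethylsilyloxy)buta-1,3-diene | C=CC(=C)O[Si](C)(C)C(C)(C)C | intermediate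
3 | (S)-(+)-carvone | CC1=CC[C@@H](CC1=O)C(C)=C | starting material
4 | 8-(tert-butyldimethylsilyloxy)-2β-isopropenyl-5β-methyl-10β-H-decal-7-en-4-one (cis-fused cycloadduct) | O=C1C[C@@H](C(C)=C)C[C@@H]2CC(O[Si](C)(C)C(C)(C)C)=CC[C@]12C | intermediate
5 | 2β-isopropenyl-5β-methyl-10β-H-decal-6-ene-4,8-dione | O=C1C[C@@H](C(C)=C)C[C@@H]2CC(=O)C=C[C@]12C | intermediate
6 | 2β-(1-hydroperoxy-1-methoxyethyl)-5β-methyl-10β-H-decal-6-ene-4,8-dione (epimers at the peroxy carbon) | O=C1C[C@@H](C(C)(OC)OO)C[C@@H]2CC(=O)C=C[C@]12C | intermediate (not isolated)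
7 | 5β-methyl-10β-H-decal-6-ene-4,8-dione | O=C1CCC[C@@H]2CC(=O)C=C[C@]12C | intermediate
8 | 4,4-ethylenedioxy-5β-methyl-10β-H-decal-6-en-8-one | O1CCOC12CCC[C@@H]3CC(=O)C=C[C@]23C | intermediate
9 | methyl 3-(bromomethyl)-4-methoxybenzoate | COC(=O)c1ccc(OC)c(CBr)c1 | starting material
10 | 9-[2-methoxy-5-(methoxycarbonyl)benzyl]-4,4-ethylenedioxy-5β-methyl-10β-H-decal-6-en-8-one (C9 epimers) | O1CCOC12CCC[C@@H]3C(Cc4cc(C(=O)OC)ccc4OC)C(=O)C=C[C@]23C | intermediate (not isolated)
11 | 9α-[2-methoxy-5-(methoxycarbonyl)benzyl]-4,4-ethylenedioxy-5β,9β-dimethyl-10β-H-decal-6-en-8-one | O1CCOC12CCC[C@@H]3[C@](C)(Cc4cc(C(=O)OC)ccc4OC)C(=O)C=C[C@]23C | intermediate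
12 | 9α-[2-methoxy-5-(methoxycarbonyl)benzyl]-4,4-ethylenedioxy-5β,9β-dimethyl-8-methylidene-10β-H-decal-6-ene | O1CCOC12CCC[C@@H]3[C@](C)(Cc4cc(C(=O)OC)ccc4OC)C(=C)C=C[C@]23C | intermediate
13 | 9α-[2-methoxy-5-(methoxycarbonyl)benzyl]-4,4-ethylenedioxy-5β,8β,9β-trimethyl-10β-H-decalin | O1CCOC12CCC[C@@H]3[C@](C)(Cc4cc(C(=O)OC)ccc4OC)[C@@H](C)CC[C@]23C | intermediate
14 | 9α-[2-hydroxy-5-(methoxycarbonyl)benzyl]-5β,8β,9β-trimethyl-10β-H-decalin-4-one | O=C1CCC[C@@H]2[C@](C)(Cc3cc(C(=O)OC)ccc3O)[C@@H](C)CC[C@]12C | intermediate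
15 | methyl 4-hydroxy-3-{[(1R,2S,4aS,8aR)-1,2,4a-trimethyl-5-methylidenedecahydronaphthalen-1-yl]methyl}benzoate (CNP0366393.2) | C=C1CCC[C@@H]2[C@](C)(Cc3cc(C(=O)OC)ccc3O)[C@@H](C)CC[C@]12C | target

## Step count and risks

Total step count: 10. Longest linear sequence: 10 steps (1 → 15; 9 steps from carvone 3).

Risk 1, step 6 (face of the second alkylation at C9, and the one-pot double alkylation). The facial preference of this cis-fused dienolate is reasoned, not known. If methyl iodide enters on the α face, or the one-pot protocol gives mixtures, the order of the two alkylations is reversed so that the benzyl group is the one that enters last on that face. The fallback sets out from 8: LiN(iPr)2 and MeI give the 9-methyl enone F1 (either C9–H epimer serves), and a second enolisation with LiN(iPr)2 followed by bromide 9 gives the quaternary centre. It comes back to the route at 11.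

Risk 2, step 8 (face of hydrogen delivery at C8). This is the least certain stereocentre, because the α face also carries the axial C1 methylene. If hydrogen arrives from the β face and the 8-epimer forms, the methyl carbon instead of hydrogen is brought in from that face. The fallback sets out from 11: conjugate reduction with LiBH(sBu)3 and trapping with PhNTf2 gives the enol triflate F2. Pd(OAc)2/PPh3 with Bu3N and HCO2H reduces it to the C7=C8 alkene F3. Simmons–Smith cyclopropanation (Et2Zn, CH2I2) on the same open face gives the cyclopropane F4 with its CH2 β and H-8 α. Hydrogenolysis of the less hindered C7–CH2 bond (H2, PtO2, AcOH) leaves the β-methyl on C8 and comes back to the route at 13.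

Risk 3, step 9 (BBr3 may also cleave the methyl ester). If the ester does not survive, the demethylation is moved to the end and done by SN2 under basic conditions. The fallback sets out from 13: aqueous HCl in THF removes the dioxolane to give the keto anisole F5. Wittig methylenation (Ph3PCH3Br, KOtBu) gives the O-methyl ether of the target F6. NaSEt in DMF at 110 °C cleaves both O-methyl groups without touching the exocyclic alkene and gives the hydroxy acid F7. MeI with KHCO3 in DMF re-methylates only the carboxylate and comes back to the route at 15.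

Further compounds

F1 | step 6 | 4,4-ethylenedioxy-5β,9-dimethyl-10β-H-decal-6-en-8-one (C9 epimers) | O1CCOC12CCC[C@@H]3C(C)C(=O)C=C[C@]23C
F2 | step 8 | 9α-[2-methoxy-5-(methoxycarbonyl)benzyl]-4,4-ethylenedioxy-5β,9β-dimethyl-10β-H-decal-7-en-8-yl trifluoromethanesulfonate | O1CCOC12CCC[C@@H]3[C@](C)(Cc4cc(C(=O)OC)ccc4OC)C(OS(=O)(=O)C(F)(F)F)=CC[C@]23C
F3 | step 8 | 9α-[2-methoxy-5-(methoxycarbonyl)benzyl]-4,4-ethylenedioxy-5β,9β-dimethyl-10β-H-decal-7-ene | O1CCOC12CCC[C@@H]3[C@](C)(Cc4cc(C(=O)OC)ccc4OC)C=CC[C@]23C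
F4 | step 8 | 7β,8β-methano-9α-[2-methoxy-5-(methoxycarbonyl)benzyl]-4,4-ethylenedioxy-5β,9β-dimethyl-10β-H-decalin | O1CCOC12CCC[C@@H]3[C@](C)(Cc4cc(C(=O)OC)ccc4OC)[C@H]5C[C@H]5C[C@]23C
F5 | step 9 | 9α-[2-methoxy-5-(methoxycarbonyl)benzyl]-5β,8β,9β-trimethyl-10β-H-decalin-4-one | O=C1CCC[C@@H]2[C@](C)(Cc3cc(C(=O)OC)ccc3OC)[C@@H](C)CC[C@]12C
F6 | step 9 | methyl 4-methoxy-3-{[(1R,2S,4aS,8aR)-1,2,4a-trimethyl-5-methylidenedecahydronaphthalen-1-yl]methyl}benzoate | C=C1CCC[C@@H]2[C@](C)(Cc3cc(C(=O)OC)ccc3OC)[C@@H](C)CC[C@]12C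
F7 | step 9 | 4-hydroxy-3-{[(1R,2S,4aS,8aR)-1,2,4a-trimethyl-5-methylidenedecahydronaphthalen-1-yl]methyl}benzoic acid | C=C1CCC[C@@H]2[C@](C)(Cc3cc(C(=O)O)ccc3O)[C@@H](C)CC[C@]12C
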